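**Strategy.** Everything rests on cutting the two C–O bonds of the 1,2-dioxane ring (O1', O2', C3'–C6'): C6'–O1' at the quaternary carbon and O2'–C3'. Because C3' and C6' flank the O–O bond as a 1,4-related pair, both bonds arise in one operation when cobalt and O2 open a 2,2-disubstituted cyclobutanol and insert O2 where its C1–C2 bond was. The precursor is such a cyclobutanol, bearing the methyl group and the two-carbon tether to the 9α-hydroxy-8α-methyl decalin. It comes from (−)-sclareol, with the cyclobutane built before C9 is oxygenated so that no protecting group is needed. The propanoate arm (C2–C3') is attached afterwards through a peroxycarbenium ion.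

Key step: step 6

Assumption (numbering): labdane numbers are used for the decalin and tether (C1–C12, C17 = methyl on C8; α/β = decalin faces, C10 methyl = β), primed numbers for the dioxane, and C2 for the propanoate α-carbon.

Remark on the chemistry: a C13 carbonyl and a C9 oxygen function are never allowed to coexist, since γ-hydroxy and γ-hydroperoxy ketones close to hemiketals. The cyclobutane is therefore finished first, and the C8/C9 pair is set by a stereospecific epoxide opening. The precursor 11 is used unprotected, as its mixture of cyclobutane stereoisomers.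

**Step 1**
Reactants: 1 (−)-sclareol
Product: 4 8α-hydroxy-14,15-dinorlabdan-13-one, via tetrol 2 (not isolated), via hydroxy aldehyde 3 (not isolated)
Conditions: OsO4 (cat.), NaIO4 (3.5 equiv), t-BuOH/H2O, 45 °C
Reagents that add atoms: none
Why: Lemieux–Johnson oxidation: catalytic osmylation of the vinyl group gives the 13,14,15-triol unit, which periodate cleaves twice (glycol cleavage, then α-hydroxy aldehyde cleavage) down to the C13 methyl ketone, while the hindered tertiary C8–OH and the ring stereocentres are untouched.

**Step 2**
Reactants: 4 8α-hydroxy-14,15-dinorlabdan-13-one; 5 cyclopropyldiphenylsulfonium tetrafluoroborate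
Product: 7 2-methyl-2-{2-[(1R,2R,4aS,8aS)-2-hydroxy-2,5,5,8a-tetramethyldecahydronaphthalen-1-yl]ethyl}cyclobutan-1-one (both epimers at the new quaternary carbon), via oxaspiropentane 6 (not isolated)
Conditions: KOH (powdered), DMSO, rt; then 1 M aq. HBF4, Et2O, rt
Reagents that add atoms: none
Why: Sulfonium cyclopropylide spiroannulation: the ylide, formed reversibly by KOH, adds to the ketone and closes the oxaspiropentane, whose acid-triggered semipinacol ring expansion gives the 2,2-disubstituted cyclobutanone; the new quaternary centre needs no control because it becomes a planar radical in step 6, and any loss of water from C8–OH in the acid phase only anticipates step 3.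

**Step 3**
Reactants: 7 hydroxy cyclobutanone
Product: 8 2-methyl-2-{2-[(4aS,8aS)-2,5,5,8a-tetramethyl-3,4,4a,5,6,7,8,8a-octahydronaphthalen-1-yl]ethyl}cyclobutan-1-one (8(9)-olefin)
Conditions: PPh3, I2, CH2Cl2, rt
Reagents that add atoms: none
Why: E1 dehydration of the tertiary alcohol through its alkoxyphosphonium iodide, with the liberated HI equilibrating the olefin isomers to the tetrasubstituted 8(9)-alkene (Zaitsev, thermodynamic control); the cyclobutanone oxygen is too remote to capture the C8 cation as a methyl ketone would (cyclic enol ether formation).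

**Step 4**
Reactants: 8 8(9)-ene cyclobutanone
Product: 9 8α,9α-epoxide of 8 (oxirane oxygen on the face opposite the C10 methyl)
Conditions: dimethyldioxirane (acetone solution), CH2Cl2, 0 °C
Reagents that add atoms: dimethyldioxirane, CC1(C)OO1
Why: Electrophilic epoxidation of the electron-rich tetrasubstituted olefin from the α face, the β face being covered by the axial C10 and 4β methyl groups; a dioxirane, unlike a peracid, leaves the cyclobutanone free of Baeyer–Villiger oxidation.

**Step 5**
Reactants: 9 epoxy cyclobutanone
Product: 11 2-methyl-2-{2-[(1R,2R,4aS,8aS)-1-hydroxy-2,5,5,8a-tetramethyldecahydronaphthalen-1-yl]ethyl}cyclobutan-1-ol (four cyclobutane stereoisomers), via epoxy cyclobutanol 10 (not isolated)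
Conditions: LiAlH4 (excess), THF, reflux; Rochelle-salt work-up
Reagents that add atoms: none
Why: Hydride first reduces the strained ketone (any cyclobutanol stereoisomer serves step 6) and then opens the epoxide by SN2 attack at C8 from the β face, the only trans-diaxial (Fürst–Plattner) mode and the one that avoids the neopentyl C9; oxygen therefore stays on C9 (α, axial) and H-8 becomes β, which places the C8 methyl equatorial and cis to the hydroxyl (8R,9R).

**Step 6**
Reactants: 11 cyclobutanol precursor
Product: 13 (6R)-6-methyl-6-{2-[(1R,2R,4aS,8aS)-1-hydroxy-2,5,5,8a-tetramethyldecahydronaphthalen-1-yl]ethyl}-1,2-dioxan-3-ol (both anomers; C6' as in the target), via hydroperoxy aldehyde 12 (not isolated)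
Conditions: Co(acac)2 (20 mol %), O2 (1 atm), 1,2-dichloroethane, 40 °C
Reagents that add atoms: dioxygen, O=O
Why: Divalent cobalt and O2 generate trivalent cobalt–oxygen species that bind the cyclobutanol as a trivalent cobalt cyclobutoxide; its homolysis gives the cyclobutoxyl radical, whose strain-driven β-scission breaks the ring bond to the quaternary carbon, leaving the C3' aldehyde and the tertiary C6' radical, which combines with triplet O2, the peroxyl radical being taken up by divalent cobalt and released as hydroperoxide 12 by exchange with the next cyclobutanol. The closest known reaction type is the Co(acac)2-catalysed aerobic oxygenative ring expansion of 2,2-disubstituted cyclobutanols to 1,2-dioxan-3-ols, a cobalt–peroxyl chain of the Mukaiyama family. The single ring formed, the 1,2-dioxane, closes by 6-exo-trig addition of the hydroperoxide oxygen to the aldehyde carbonyl (O2'–C3'), after C6'–O1' has been made by radical–O2 combination. C6' is set without control, because O2 meets a planar acyclic tertiary radical far from the decalin, so both C6' epimers should form and 13 is to be separated from its epimer by chromatography (preparative HPLC if needed); the anomeric C3' centre is transient and is erased in step 9. The selectivity the step needs is regioselective scission, secured by the methyl- and alkyl-bearing ring carbon (tertiary versus primary radical), so that all four stereoisomers of 11 converge. The unstrained, hindered tertiary C9–OH has no driving force to enter the alkoxyl-radical manifold, and the saturated decalin offers no competing radical site.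

**Step 7**
Reactants: 13 dioxanol
Product: 14 (6R)-6-methyl-6-{2-[(1R,2R,4aS,8aS)-1-hydroxy-2,5,5,8a-tetramethyldecahydronaphthalen-1-yl]ethyl}-1,2-dioxan-3-yl acetate (both anomers)
Conditions: Ac2O, pyridine, DMAP (cat.), CH2Cl2, 0 °C
Reagents that add atoms: acetic anhydride, CC(=O)OC(C)=O
Why: DMAP-catalysed acylation of the peroxyhemiacetal hydroxyl turns C3' into an ionisable peroxyacetal; the hindered tertiary C9–OH should not be acylated, and both anomers are carried on because they converge on one cation.

**Step 8**
Reactants: 15 methyl propanoate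
Product: 17 (E)-1-methoxy-1-(trimethylsilyloxy)prop-1-ene, via lithium enolate 16 (not isolated)
Conditions: LiN(i-Pr)2, THF, −78 °C; then TMSCl, −78 °C → rt
Reagents that add atoms: chlorotrimethylsilane, C[Si](C)(C)Cl
Why: Kinetic ester enolisation followed by O-silylation gives the silyl ketene acetal, mainly the isomer with methyl trans to the silyloxy group; its geometry matters little in the open transition state of step 9.

**Step 9**
Reactants: 14 dioxanyl acetate; 17 silyl ketene acetal
Product: 19 methyl (2S)-2-[(3S,6S)-6-methyl-6-{2-[(1R,2R,4aS,8aS)-1-hydroxy-2,5,5,8a-tetramethyldecahydronaphthalen-1-yl]ethyl}-1,2-dioxan-3-yl]propanoate, via peroxycarbenium triflate 18 (not isolated)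
Conditions: TMSOTf (0.2 equiv), CH2Cl2, −78 °C
Reagents that add atoms: none
Why: Mukaiyama-type addition to a peroxycarbenium ion: TMSOTf ionises the anomeric acetate and the ketene acetal attacks C3' through an open transition state to form C2–C3'; the two C6' substituents are similar in size, so C3' and C2 should arise with modest substrate control at best, and the (2S,3'S) isomer 19, with the side chain trans to the tether, is to be isolated from the other diastereomers by preparative HPLC, while the hindered C9–OH is expected to stay unsilylated at −78 °C.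

**Step 10**
Reactants: 19 methyl ester
Product: 20 (2S)-2-[(3S,6S)-6-methyl-6-{2-[(1R,2R,4aS,8aS)-1-hydroxy-2,5,5,8a-tetramethyldecahydronaphthalen-1-yl]ethyl}-1,2-dioxan-3-yl]propanoic acid (target)
Conditions: LiOH, THF/MeOH/H2O, 0 °C → rt; then 1 M HCl to pH 3
Reagents that add atoms: lithium hydroxide, [Li+].[OH-]
Why: Saponification at low temperature, which a dialkyl peroxide tolerates and which should keep C2 epimerisation and β-elimination of the peroxide oxygen (retro-oxa-Michael opening) in check; acidification frees the acid.

**Compound list**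

1 | (−)-sclareol, (13R)-labd-14-ene-8α,13-diol | C=C[C@](C)(O)CC[C@H]1[C@](C)(O)CC[C@H]2C(C)(C)CCC[C@@]21C | starting material
2 | (13R)-labdane-8α,13,14,15-tetrol (C14 epimers) | OCC(O)[C@](C)(O)CC[C@H]1[C@](C)(O)CC[C@H]2C(C)(C)CCC[C@@]21C | intermediate (not isolated)
3 | (13R)-8α,13-dihydroxy-15-norlabdan-14-al | O=C[C@](C)(O)CC[C@H]1[C@](C)(O)CC[C@H]2C(C)(C)CCC[C@@]21C | intermediate (not isolated)
4 | 8α-hydroxy-14,15-dinorlabdan-13-one | CC(=O)CC[C@H]1[C@](C)(O)CC[C@H]2C(C)(C)CCC[C@@]21C | intermediate
5 | cyclopropyldiphenylsulfonium tetrafluoroborate | F[B-](F)(F)F.C1CC1[S+](c1ccccc1)c1ccccc1 | starting material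
6 | 2-methyl-2-[2-(8α-hydroxy-decalinyl)ethyl]-1-oxaspiro[2.2]pentane (both epimers) | CC1(CC[C@H]2[C@](C)(O)CC[C@H]3C(C)(C)CCC[C@@]32C)OC14CC4 | intermediate (not isolated)
7 | 2-methyl-2-{2-[(1R,2R,4aS,8aS)-2-hydroxy-2,5,5,8a-tetramethyldecahydronaphthalen-1-yl]ethyl}cyclobutan-1-one (both epimers) | O=C1CCC1(C)CC[C@H]2[C@](C)(O)CC[C@H]3C(C)(C)CCC[C@@]32C | intermediate
8 | 2-methyl-2-{2-[(4aS,8aS)-2,5,5,8a-tetramethyl-3,4,4a,5,6,7,8,8a-octahydronaphthalen-1-yl]ethyl}cyclobutan-1-one | O=C1CCC1(C)CCC2=C(C)CC[C@H]3C(C)(C)CCC[C@@]32C | intermediate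
9 | 8α,9α-epoxide of 8 | O=C1CCC1(C)CC[C@]23O[C@]3(C)CC[C@H]4C(C)(C)CCC[C@@]42C | intermediate
10 | 8α,9α-epoxy cyclobutanol (present as its alkoxyaluminate) | OC1CCC1(C)CC[C@]23O[C@]3(C)CC[C@H]4C(C)(C)CCC[C@@]42C | intermediate (not isolated)
11 | 2-methyl-2-{2-[(1R,2R,4aS,8aS)-1-hydroxy-2,5,5,8a-tetramethyldecahydronaphthalen-1-yl]ethyl}cyclobutan-1-ol (cyclobutane stereoisomers) | OC1CCC1(C)CC[C@@]2(O)[C@H](C)CC[C@H]3C(C)(C)CCC[C@@]32C | intermediate (key-step precursor)
12 | 4-hydroperoxy-4-methyl-6-(9α-hydroxy-8α-methyl-decalin-9-yl)hexanal (both C6' epimers) | O=CCCC(C)(CC[C@@]1(O)[C@H](C)CC[C@H]2C(C)(C)CCC[C@@]21C)OO | intermediate (not isolated)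
13 | (6R)-6-methyl-6-{2-[(1R,2R,4aS,8aS)-1-hydroxy-2,5,5,8a-tetramethyldecahydronaphthalen-1-yl]ethyl}-1,2-dioxan-3-ol (anomers) | OC1CC[C@@](C)(CC[C@@]2(O)[C@H](C)CC[C@H]3C(C)(C)CCC[C@@]32C)OO1 | intermediate (key-step product)
14 | 3-acetate of 13 (anomers) | CC(=O)OC1CC[C@@](C)(CC[C@@]2(O)[C@H](C)CC[C@H]3C(C)(C)CCC[C@@]32C)OO1 | intermediate
15 | methyl propanoate | CCC(=O)OC | starting material
16 | lithium enolate of methyl propanoate (OLi trans to methyl) | C/C=C(\OC)[O-].[Li+] | intermediate (not isolated)
17 | (E)-1-methoxy-1-(trimethylsilyloxy)prop-1-ene | C/C=C(\OC)O[Si](C)(C)C | intermediate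
18 | 6-methyl-6-tethered 1,2-dioxan-3-ylium triflate | [O+]1=CCC[C@@](C)(CC[C@@]2(O)[C@H](C)CC[C@H]3C(C)(C)CCC[C@@]32C)O1.[O-]S(=O)(=O)C(F)(F)F | intermediate (not isolated)
19 | methyl (2S)-2-[(3S,6S)-6-methyl-6-{2-[(1R,2R,4aS,8aS)-1-hydroxy-2,5,5,8a-tetramethyldecahydronaphthalen-1-yl]ethyl}-1,2-dioxan-3-yl]propanoate | C[C@H](C(=O)OC)[C@@H]1CC[C@@](C)(CC[C@@]2(O)[C@H](C)CC[C@H]3C(C)(C)CCC[C@@]32C)OO1 | intermediate
20 | (2S)-2-[(3S,6S)-6-methyl-6-{2-[(1R,2R,4aS,8aS)-1-hydroxy-2,5,5,8a-tetramethyldecahydronaphthalen-1-yl]ethyl}-1,2-dioxan-3-yl]propanoic acid | C[C@H](C(=O)O)[C@@H]1CC[C@@](C)(CC[C@@]2(O)[C@H](C)CC[C@H]3C(C)(C)CCC[C@@]32C)OO1 | target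

**Totals.** Total step count: 10. Longest linear sequence: 9 steps (steps 1–7, 9, 10); step 8 is a one-step side branch.

**Steps most likely to fail**

1. Step 6 (key step). The chain may run poorly on this hindered diol (slow ligand exchange at cobalt). The secondary cyclobutanol may be dehydrogenated instead of fragmenting, or the hydroperoxy aldehyde may decompose before it closes. Fallback, which separates C–C cleavage from oxygenation and sets out from 11: one-electron oxidation with Mn(OAc)3 and Cu(OAc)2 in AcOH opens the cyclobutanol, and divalent copper oxidises the tertiary radical to the olefin. This should give the 4-methylidene aldehyde F1, together with double-bond isomers that converge in the next but one operation. The aldehyde is masked as the dimethyl acetal F2 (HC(OMe)3, PPTS, MeOH). Mukaiyama–Isayama hydroperoxysilylation (Co(thd)2 [thd = 2,2,6,6-tetramethylheptane-3,5-dionate], Et3SiH, O2, 1,2-dichloroethane) then places a triethylsilylperoxy group at the tertiary C6', giving the silyl peroxide F3. Dilute HCl in aqueous THF removes silyl group and acetal, and the freed hydroperoxy aldehyde 12 closes to 13, where the route is rejoined.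

2. Step 5. SN2 delivery of hydride to the fully substituted C8 beneath a 1,3-diaxial methyl may be slow, so that incomplete conversion or base-type elimination of the epoxide could take over.

3. Step 9. Facial discrimination at C3' and C2 may be low, leaving little of the needed isomer. Silyl transfer to the C9 hydroxyl or Lewis-acid fragmentation of the peroxide could also erode the step. Fallback without a Lewis acid, which sets out from 13: Wittig olefination of the lactol with the stabilised ylide Ph3P=C(CH3)CO2Me (toluene, rt) traps the open-chain aldehyde as the (E)-hydroperoxy enoate F4. Et2NH in CF3CH2OH then closes the dioxane by intramolecular 6-exo-trig oxa-Michael addition of the hydroperoxide, a reversible closure that should favour the isomer with both large groups equatorial. After HPLC this gives 19.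

**Further compounds**

F1 | step 6 | 4-methylidene-6-(9α-hydroxy-8α-methyl-decalin-9-yl)hexanal | O=CCCC(=C)CC[C@@]1(O)[C@H](C)CC[C@H]2C(C)(C)CCC[C@@]21C
F2 | step 6 | dimethyl acetal of F1 | COC(CCC(=C)CC[C@@]1(O)[C@H](C)CC[C@H]2C(C)(C)CCC[C@@]21C)OC
F3 | step 6 | 4-methyl-4-(triethylsilylperoxy) dimethyl acetal (both C6' epimers) | COC(CCC(C)(OO[Si](CC)(CC)CC)CC[C@@]1(O)[C@H](C)CC[C@H]2C(C)(C)CCC[C@@]21C)OC
F4 | step 9 | methyl (E)-6-hydroperoxy-2,6-dimethyl-8-(9α-hydroxy-8α-methyl-decalin-9-yl)oct-2-enoate (C6' as in 13) | COC(=O)/C(C)=C/CC[C@@](C)(CC[C@@]1(O)[C@H](C)CC[C@H]2C(C)(C)CCC[C@@]21C)OO
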